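The route rests on closing the butenolide (ring O15–C15–C14=C13–C16) through its C13–C16 bond, two carbons that are both electrophilic in any simple precursor. The lactone carbonyl C16 is therefore parked on O15 as the methyl carbonate of a (Z)-13-iodoallylic alcohol. Iodine–lithium exchange reverses the polarity of C13, which attacks C16 (5-exo-trig) and delivers the α-substituted butenolide in one operation. The step exploits the cis placement of the C13 substituent and C15 on the endocyclic C13=C14 bond, which holds carbanion and carbonate within reach. The ent-decalin with its four stereocentres comes from andrographolide: ozonolysis excises its over-oxidised lactone, C3 is deoxygenated, C20 is oxidised from O19 by radical hydrogen transfer, and C8 is re-methylenated.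

Key step: step 12

Remark: labdane numbering is used (decalin C1–C10; C17 on C8; C18 methyl and C19 CH2O on C4; C20 on C10; side chain C11–C16 with O15 on C15 and C16 the lactone carbonyl). The stereocentres C4, C5, C9 and C10 are taken unchanged from andrographolide, and the C3 and C14 centres of andrographolide are deleted.
Remark: the acetal carbon C20 in 9–13 and 15–21 (and in 20 also the carbon C16) is expected as a mixture of epimers and is left open in the SMILES; C20 becomes achiral again in step 13.

Step 1
Reactants: 1 andrographolide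
Product: 3 3,12,19-trihydroxy-13,14,15,16,17-pentanor-ent-labdan-8-one (3-OH as in andrographolide), via keto aldehyde 2 (not isolated)
Conditions: O3, CH2Cl2/MeOH, −78 °C; Me2S, −78 °C→rt; then NaBH(OAc)3, AcOH, 1,2-dichloroethane, rt
Reagents that add atoms: ozone, O=[O+][O-]
Why: Ozonolysis cleaves both the C8=C17 and the C12=C13 double bonds, and triacetoxyborohydride then reduces the C12 aldehyde but not the hindered C8 ketone, while C9 keeps its equatorial (thermodynamic) side chain.

Step 2
Reactants: 3
Product: 4 12-O-(tert-butyldiphenylsilyl) ether of 3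
Conditions: TBDPSCl (1.05 equiv), imidazole, CH2Cl2/DMF, −20→0 °C
Reagents that add atoms: tert-butyldiphenylsilyl chloride, CC(C)(C)[Si](Cl)(c1ccccc1)c1ccccc1
Why: Silyl ether formation with the bulky chlorosilane should select the unhindered primary 12-OH over the neopentyl 19-OH and the secondary 3-OH.

Step 3
Reactants: 4
Product: 5 3,19-cyclic thionocarbonate of 4
Conditions: 1,1'-thiocarbonyldiimidazole, DMAP (cat.), toluene, 80 °C
Reagents that add atoms: 1,1'-thiocarbonyldiimidazole, S=C(n1ccnc1)n1ccnc1
Why: Thiocarbonylation of the 1,3-related 3-OH and 19-OH closes a six-membered cyclic thionocarbonate that activates C3 and masks O19 at once.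

Step 4
Reactants: 5
Product: 7 12-(tert-butyldiphenylsilyloxy)-19-hydroxy-13,14,15,16,17-pentanor-ent-labdan-8-one, via S-stannyl thiolcarbonate 6 (not isolated)
Conditions: Bu3SnH, AIBN, toluene, 110 °C; then NaOH, MeOH/H2O, rt
Reagents that add atoms: none
Why: Barton–McCombie deoxygenation of the cyclic thionocarbonate, in which the stannyl radical adds to sulfur, the adduct fragments toward the secondary C3 radical and not the neopentyl primary C19 radical, hydrogen transfer gives C3H2, and mild base frees O19 from the residual thiolcarbonate.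

Step 5
Reactants: 7
Product: 10 12-(tert-butyldiphenylsilyloxy)-19,20-epoxy-20-methoxy-13,14,15,16,17-pentanor-ent-labdan-8-one, via iodo alcohol 8 (not isolated), via lactol 9 (not isolated)
Conditions: PhI(OAc)2 (excess), I2, cyclohexane/CH2Cl2, hν (W lamp), rt; aq Na2S2O3; then MeOH, CSA (cat.), rt
Reagents that add atoms: methanol, CO
Why: Hypoiodite reaction under iodine(III)/iodine photolysis (Suárez conditions), in which the O19 alkoxy radical abstracts hydrogen from the syn-diaxial C20 methyl through a seven-membered transition state, a second abstraction–oxidation cycle at the CH2I carbon leads to the bridged lactol on work-up, and acid methanolysis gives the methyl acetal, whose C20 configuration is of no consequence.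

Step 6
Reactants: 10
Product: 11 12-(tert-butyldiphenylsilyloxy)-19,20-epoxy-20-methoxy-13,14,15,16-tetranor-ent-labd-8(17)-ene
Conditions: Ph3PCH3Br, KOtBu, toluene, 90 °C
Reagents that add atoms: methyltriphenylphosphonium bromide, C[P+](c1ccccc1)(c1ccccc1)c1ccccc1.[Br-]
Why: Wittig methylenation of the hindered C8 ketone under forcing conditions restores the exocyclic C8=C17 alkene, and C9 keeps its equatorial side chain, which is also the thermodynamic epimer should enolisation occur.

Step 7
Reactants: 11
Product: 12 19,20-epoxy-20-methoxy-13,14,15,16-tetranor-ent-labd-8(17)-en-12-ol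
Conditions: TBAF, THF, rt
Reagents that add atoms: none
Why: Fluoride-mediated desilylation frees the primary 12-OH and leaves the acetal and the alkene untouched.

Step 8
Reactants: 12
Product: 13 12-iodo-19,20-epoxy-20-methoxy-13,14,15,16-tetranor-ent-labd-8(17)-ene
Conditions: PPh3, I2, imidazole, CH2Cl2, 0 °C→rt
Reagents that add atoms: iodine, II
Why: Appel-type iodination converts the unhindered primary alcohol into the iodide by SN2 displacement of the alkoxyphosphonium ion under buffered conditions that spare the acetal.

Step 9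
Reactants: 13; 14 prop-2-yn-1-ol
Product: 15 19,20-epoxy-20-methoxy-16-nor-ent-labd-8(17)-en-13-yn-15-ol
Conditions: 14 (3 equiv), n-BuLi (6 equiv), THF/DMPU, −78→0 °C; then 13, 0 °C→rt; H2O
Reagents that add atoms: none
Why: Acetylide SN2 alkylation of the C,O-dilithio derivative of propargyl alcohol by the primary iodide forms the C12–C13 bond and brings in C13–C15 with O15.

Step 10
Reactants: 15
Product: 17 (13Z)-13-iodo-19,20-epoxy-20-methoxy-16-nor-ent-labda-8(17),13-dien-15-ol, via vinylalanate 16 (not isolated)
Conditions: Red-Al, THF, 0 °C→rt; EtOAc; then I2, THF, −78 °C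
Reagents that add atoms: iodine, II
Why: Trans-hydroalumination of the propargylic alcohol places aluminium on the distal carbon C13 within a five-membered oxa-alanate, and iodinolysis with retention gives the (Z)-3-iodoallylic alcohol with iodine and CH2OH cis.

Step 11
Reactants: 17
Product: 18 15-O-methoxycarbonyl derivative (methyl carbonate) of 17
Conditions: ClCO2Me, pyridine, CH2Cl2, 0 °C
Reagents that add atoms: methyl chloroformate, COC(=O)Cl
Why: Carbonate formation by acylation of the primary allylic alcohol attaches the future lactone carbonyl C16 to O15.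

Step 12
Reactants: 18
Product: 21 19,20-epoxy-20-methoxy-ent-labda-8(17),13-dien-16,15-olide, via vinyllithium 19 (not isolated), via lithium hemiorthoester 20 (not isolated)
Conditions: t-BuLi (2.1 equiv), Et2O/THF, −100→−78 °C, high dilution; AcOH quench at −78 °C
Reagents that add atoms: none
Why: Iodine–lithium exchange at C13 (the second equivalent of t-BuLi destroys t-BuI) outruns any addition to the carbonate and gives vinyllithium 19 with retention of the geometry, so the carbanion at C13 and the carbonate carbon C16 sit cis on the O15–C15–C14=C13 tether. Intramolecular addition to C16 forms the C13–C16 bond and closes the five-membered ring in the 5-exo-trig mode to alkoxide 20, which collapses to the butenolide by loss of methoxide; if the ring O15–C16 bond breaks instead, the (Z)-γ-alkoxido enoate re-closes at once onto its ester, so both collapse paths converge on 21. The closest known reaction type is the Parham cyclisation (halogen–lithium exchange followed by intramolecular attack on a tethered carboxylic acid derivative), of which this is the vinylogous, lactone-forming case. No stereocentre is formed, and the endocyclic C13=C14 geometry is fixed by the ring and was secured by the cis placement of iodine and CH2O in 17. The selectivity needed is exchange before carbonyl attack and cyclisation before intermolecular addition to the new lactone, which the low temperature, the dilution and the five-membered transition state secure; the methyl acetal and the exocyclic alkene are inert to t-BuLi at this temperature.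

Step 13
Reactants: 21
Product: 22 19-hydroxy-20,20-(propane-1,3-diyldithio)-ent-labda-8(17),13-dien-16,15-olide
Conditions: HS(CH2)3SH, BF3·OEt2, CH2Cl2, −40→−20 °C, dark
Reagents that add atoms: propane-1,3-dithiol, SCCCS
Why: Lewis acid-promoted transthioacetalisation opens the bridged mixed acetal to the C20 1,3-dithiane, driven by the two C–S bonds, and thereby releases the 19-hydroxyl.

Step 14
Reactants: 22
Product: 23 19-acetoxy-20,20-(propane-1,3-diyldithio)-ent-labda-8(17),13-dien-16,15-olide
Conditions: Ac2O, pyridine, DMAP (cat.), CH2Cl2, 0 °C→rt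
Reagents that add atoms: acetic anhydride, CC(=O)OC(C)=O
Why: DMAP-catalysed acetylation esterifies the neopentyl primary 19-OH, the only hydroxyl present.

Step 15
Reactants: 23
Product: 24 19-acetoxy-20-oxo-ent-labda-8(17),13-dien-16,15-olide (target)
Conditions: PhI(OCOCF3)2, MeCN/H2O (9:1), 0 °C, short reaction time
Reagents that add atoms: water, O
Why: Oxidative hydrolysis of the dithiane with bis(trifluoroacetoxy)iodobenzene unmasks the C20 aldehyde, which has no α-hydrogen and cannot epimerise, without touching the acetate, the butenolide or the exocyclic alkene.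

Compound list
1 | andrographolide | C=C1CC[C@@H]2[C@](C)(CO)[C@H](O)CC[C@@]2(C)[C@@H]1C/C=C1/C(=O)OC[C@H]1O | starting material
2 | 3,19-dihydroxy-8-oxo-13,14,15,16,17-pentanor-ent-labdan-12-al (keto aldehyde) | O=C1CC[C@@H]2[C@](C)(CO)[C@H](O)CC[C@@]2(C)[C@@H]1CC=O | intermediate
3 | 3,12,19-trihydroxy-13,14,15,16,17-pentanor-ent-labdan-8-one (3-OH as in andrographolide) | O=C1CC[C@@H]2[C@](C)(CO)[C@H](O)CC[C@@]2(C)[C@@H]1CCO | intermediate
4 | 12-O-(tert-butyldiphenylsilyl) ether of 3 | O=C1CC[C@@H]2[C@](C)(CO)[C@H](O)CC[C@@]2(C)[C@@H]1CCO[Si](c1ccccc1)(c1ccccc1)C(C)(C)C | intermediate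
5 | 3,19-cyclic thionocarbonate of 4 | O=C1CC[C@@H]2[C@]3(C)COC(=S)O[C@@H]3CC[C@@]2(C)[C@@H]1CCO[Si](c1ccccc1)(c1ccccc1)C(C)(C)C | intermediate
6 | O-(19-yl) S-tributylstannyl thiolcarbonate of the 3-deoxy compound | O=C1CC[C@@H]2[C@](C)(COC(=O)S[Sn](CCCC)(CCCC)CCCC)CCC[C@@]2(C)[C@@H]1CCO[Si](c1ccccc1)(c1ccccc1)C(C)(C)C | intermediate
7 | 12-(tert-butyldiphenylsilyloxy)-19-hydroxy-13,14,15,16,17-pentanor-ent-labdan-8-one | O=C1CC[C@@H]2[C@](C)(CO)CCC[C@@]2(C)[C@@H]1CCO[Si](c1ccccc1)(c1ccccc1)C(C)(C)C | intermediate
8 | 20-iodo derivative of 7 (20-iodo-19-ol) | O=C1CC[C@@H]2[C@](C)(CO)CCC[C@@]2(CI)[C@@H]1CCO[Si](c1ccccc1)(c1ccccc1)C(C)(C)C | intermediate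
9 | 19,20-epoxy-20-hydroxy lactol (C20 epimers) | O=C1CC[C@@H]2[C@@]3(C)CCC[C@]2([C@@H]1CCO[Si](c1ccccc1)(c1ccccc1)C(C)(C)C)C(O)OC3 | intermediate
10 | 12-(tert-butyldiphenylsilyloxy)-19,20-epoxy-20-methoxy-13,14,15,16,17-pentanor-ent-labdan-8-one (C20 epimers) | O=C1CC[C@@H]2[C@@]3(C)CCC[C@]2([C@@H]1CCO[Si](c1ccccc1)(c1ccccc1)C(C)(C)C)C(OC)OC3 | intermediate
11 | 12-(tert-butyldiphenylsilyloxy)-19,20-epoxy-20-methoxy-13,14,15,16-tetranor-ent-labd-8(17)-ene | C=C1CC[C@@H]2[C@@]3(C)CCC[C@]2([C@@H]1CCO[Si](c1ccccc1)(c1ccccc1)C(C)(C)C)C(OC)OC3 | intermediate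
12 | 19,20-epoxy-20-methoxy-13,14,15,16-tetranor-ent-labd-8(17)-en-12-ol | C=C1CC[C@@H]2[C@@]3(C)CCC[C@]2([C@@H]1CCO)C(OC)OC3 | intermediate
13 | 12-iodo-19,20-epoxy-20-methoxy-13,14,15,16-tetranor-ent-labd-8(17)-ene | C=C1CC[C@@H]2[C@@]3(C)CCC[C@]2([C@@H]1CCI)C(OC)OC3 | intermediate
14 | prop-2-yn-1-ol | C#CCO | starting material
15 | 19,20-epoxy-20-methoxy-16-nor-ent-labd-8(17)-en-13-yn-15-ol | C=C1CC[C@@H]2[C@@]3(C)CCC[C@]2([C@@H]1CCC#CCO)C(OC)OC3 | intermediate
16 | sodium bis(2-methoxyethoxy) oxa-alanate with Al on C13 and O15 | C=C1CC[C@@H]2[C@@]3(C)CCC[C@]2([C@@H]1CCC1=CCO[Al-]1(OCCOC)OCCOC)C(OC)OC3.[Na+] | intermediate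
17 | (13Z)-13-iodo-19,20-epoxy-20-methoxy-16-nor-ent-labda-8(17),13-dien-15-ol | C=C1CC[C@@H]2[C@@]3(C)CCC[C@]2([C@@H]1CC/C(I)=C/CO)C(OC)OC3 | intermediate
18 | methyl carbonate of 17 | C=C1CC[C@@H]2[C@@]3(C)CCC[C@]2([C@@H]1CC/C(I)=C/COC(=O)OC)C(OC)OC3 | intermediate
19 | (13E)-13-lithio analogue of 18 | C=C1CC[C@@H]2[C@@]3(C)CCC[C@]2([C@@H]1CC/C([Li])=C/COC(=O)OC)C(OC)OC3 | intermediate
20 | lithium 2-methoxy-2,5-dihydrofuran-2-olate (tetrahedral adduct at C16) | C=C1CC[C@@H]2[C@@]3(C)CCC[C@]2([C@@H]1CCC1=CCOC1(OC)O[Li])C(OC)OC3 | intermediate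
21 | 19,20-epoxy-20-methoxy-ent-labda-8(17),13-dien-16,15-olide | C=C1CC[C@@H]2[C@@]3(C)CCC[C@]2([C@@H]1CCC1=CCOC1=O)C(OC)OC3 | intermediate
22 | 19-hydroxy-20,20-(propane-1,3-diyldithio)-ent-labda-8(17),13-dien-16,15-olide | C=C1CC[C@@H]2[C@](C)(CO)CCC[C@@]2(C2SCCCS2)[C@@H]1CCC1=CCOC1=O | intermediate
23 | 19-acetoxy-20,20-(propane-1,3-diyldithio)-ent-labda-8(17),13-dien-16,15-olide | C=C1CC[C@@H]2[C@](C)(COC(C)=O)CCC[C@@]2(C2SCCCS2)[C@@H]1CCC1=CCOC1=O | intermediate
24 | 19-acetoxy-20-oxo-ent-labda-8(17),13-dien-16,15-olide | C=C1CC[C@@H]2[C@](C)(COC(C)=O)CCC[C@@]2(C=O)[C@@H]1CCC1=CCOC1=O | target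

Total step count: 15. Longest linear sequence: 15 steps (1 → 24).

The three steps most likely to fail are steps 5, 12 and 13.

First risk, step 5. The process at risk is control of the hydrogen transfer and of the oxidation level. The O19 alkoxy radical may abstract from C2–H or C6–H or lose formaldehyde by β-scission, and closure of the 20-iodo alcohol to the 19,20-ether may outrun the second oxidation. The fallback sets out from 7 and replaces the iodine-based chain by a nitrite photolysis that reaches the aldehyde level in a single transfer. Nitrosyl chloride in pyridine should convert 7 into the 19-nitrite ester F1 . Irradiation (Barton nitrite reaction) should transfer NO to C20 and, after tautomerisation of the nitroso compound, give the 19-hydroxy C20 aldoxime F2 . Exchange deoximation with levulinic acid in aqueous HCl should release lactol 9, which under the methanol/CSA conditions of step 5 comes back to the route at 10.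

Second risk, step 12. The process at risk is loss of the vinyllithium before ring closure (protonation, or attack of t-BuLi on the carbonate) and addition of organolithium to the lactone once formed. The fallback sets out from 17 and gives up the carbonate tether in favour of a known carbonylation. PdCl2(PPh3)2 (cat.), CO (1 atm), Et3N, THF should insert CO at C13 and let O15 close the lactone. It comes back to the route at 21 and has no new compound on its way, which is what the entry F0 records.

Third risk, step 13. The process at risk is acid-promoted migration of the exocyclic C8=C17 double bond into the ring, or addition of the thiol to it or to the butenolide, while the hindered bridged acetal opens slowly. The fallback sets out from 21 and avoids thiols and Lewis acid. Dilute aqueous HCl in THF should give the 19,20-epoxy-20-hydroxy lactol F3 . Luche reduction (NaBH4, CeCl3, MeOH, −20 °C) should then give the 19,20-diol F4 . Acetylation with one equivalent of Ac2O in pyridine at 0 °C should favour the less hindered 19-OH and give the 19-acetoxy-20-hydroxy compound F5 . Dess–Martin oxidation of the remaining 20-OH comes back to the route at 24.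

Further compounds
F1 | step 5 | 19-nitrite ester of ketone 7 | O=C1CC[C@@H]2[C@](C)(CON=O)CCC[C@@]2(C)[C@@H]1CCO[Si](c1ccccc1)(c1ccccc1)C(C)(C)C
F2 | step 5 | 12-(tert-butyldiphenylsilyloxy)-19-hydroxy-8-oxo-13,14,15,16,17-pentanor-ent-labdan-20-al oxime | O=C1CC[C@@H]2[C@](C)(CO)CCC[C@@]2(C=NO)[C@@H]1CCO[Si](c1ccccc1)(c1ccccc1)C(C)(C)C
F0 | step 12 | none | none
F3 | step 13 | 19,20-epoxy-20-hydroxy-ent-labda-8(17),13-dien-16,15-olide | C=C1CC[C@@H]2[C@@]3(C)CCC[C@]2([C@@H]1CCC1=CCOC1=O)C(O)OC3
F4 | step 13 | 19,20-dihydroxy-ent-labda-8(17),13-dien-16,15-olide | C=C1CC[C@@H]2[C@](C)(CO)CCC[C@@]2(CO)[C@@H]1CCC1=CCOC1=O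
F5 | step 13 | 19-acetoxy-20-hydroxy-ent-labda-8(17),13-dien-16,15-olide | C=C1CC[C@@H]2[C@](C)(COC(C)=O)CCC[C@@]2(CO)[C@@H]1CCC1=CCOC1=O
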